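**Plan**
- Retrosynthesis: the C6–O angelate bond and the C11=C13 methylene are cut first. The Z C4=C5 bond is traced to a C4–SO2–C5 bridge, S–C5 to a thiolate alkylation, and O–C3/C1–C2 of the furanone to an α'-hydroxy ynone. C5–C6 goes back to a diazoketone homologation, C7–C8 to a boron aldol, and C8–C9 to an epoxide opening.
- Forward: (S)-2-methylglycidol gives the C8 aldehyde, and syn-aldol/lactonisation builds the γ-lactone. Alkynylation and oxa-Michael closure build the 3(2H)-furanone, and S-alkylation closes an eleven-membered thiacycle. SO2 extrusion contracts it to the ten-membered carbocycle; methylenation and angeloylation finish.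
- Enabling feature: C4 of the C4=C5 alkene (bearing the C15 methyl) is the γ-carbon of the furanone (C1 ketone, C2=C3 enol ether, ring O to C10). A C4–SO2–C5 unit in the C1–C10 ring is therefore acidified at C4, halogenated there and excised, and the O-bridged ring admits only the Z alkene.
- Stereochemistry: C10 comes from (S)-2-methylglycidol. C7 and C8 come from the (R)-4-benzyloxazolidinone syn-aldol (syn adduct gives the trans-lactone). C6 comes from an (R)-CBS reduction of a chloromethyl ketone. The angelate Z geometry comes from angelic acid.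

Key step: step 21

Remark: germacrane locants are used throughout. The sp3 centres C4, carbinol C1 and aminomethyl-bearing C11 are carried as epimer mixtures because each becomes sp2 later. TBS = tert-butyldimethylsilyl, Trt = triphenylmethyl.

Step 1
Reactants: 1 (S)-2-methylglycidol
Product: 2 (2R)-2-methylpent-4-ene-1,2-diol
Conditions: CH2=CHMgBr (3 equiv), CuI (10 mol%), THF, −30 → 0 °C; aq. NH4Cl
Reagents that add atoms: vinylmagnesium bromide, C=C[Mg]Br
Why: Copper-catalysed Grignard opening of the epoxide at its CH2 terminus (SN2) should leave the quaternary C10–O centre untouched, and the Payne-rearranged alkoxide is the same enantiomer, so no erosion is expected.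

Step 2
Reactants: 2 (2R)-2-methylpent-4-ene-1,2-diol
Product: 3 (4R)-2,2,4-trimethyl-4-(prop-2-en-1-yl)-1,3-dioxolane
Conditions: Me2C(OMe)2, PPTS (cat.), CH2Cl2, rt
Reagents that add atoms: 2,2-dimethoxypropane, COC(C)(C)OC
Why: Acid-catalysed transketalisation should protect the primary/tertiary 1,2-diol as its isopropylidene acetal.

Step 3
Reactants: 3 (4R)-2,2,4-trimethyl-4-(prop-2-en-1-yl)-1,3-dioxolane
Product: 5 [(4R)-2,2,4-trimethyl-1,3-dioxolan-4-yl]acetaldehyde, via secondary ozonide 4 (not isolated)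
Conditions: O3, CH2Cl2, −78 °C; PPh3, −78 °C → rt
Reagents that add atoms: ozone, [O-][O+]=O
Why: Ozonolysis with reductive work-up should cleave the terminal alkene to the C8 aldehyde without touching the acetal.

Step 4
Reactants: 6 (R)-4-benzyl-1,3-oxazolidin-2-one; 7 methyl 4-chloro-4-oxobutanoate
Product: 8 methyl 4-[(4R)-4-benzyl-2-oxo-1,3-oxazolidin-3-yl]-4-oxobutanoate
Conditions: n-BuLi, THF, −78 °C; then 7, −78 → 0 °C
Reagents that add atoms: none
Why: N-Acylation of the lithiated oxazolidinone by the acid chloride is the standard entry to Evans imides.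

Step 5
Reactants: 8 methyl 4-[(4R)-4-benzyl-2-oxo-1,3-oxazolidin-3-yl]-4-oxobutanoate; 5 [(4R)-2,2,4-trimethyl-1,3-dioxolan-4-yl]acetaldehyde
Product: 10 (4R)-4-benzyl-3-{[(2S,3R)-5-oxo-2-{[(4R)-2,2,4-trimethyl-1,3-dioxolan-4-yl]methyl}oxolan-3-yl]carbonyl}-1,3-oxazolidin-2-one, via open-chain syn-aldol adduct 9 (not isolated)
Conditions: Bu2BOTf (1.1 equiv), i-Pr2NEt (1.3 equiv), CH2Cl2, −78 → 0 °C; 5, −78 → 0 °C; pH 7 buffer, MeOH, 30% H2O2, 0 °C; then PPTS (cat.), CH2Cl2, rt
Reagents that add atoms: none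
Why: Evans syn-aldol through the Z-boron enolate and a Zimmerman–Traxler transition state, with the (R)-benzyl auxiliary fixing the enolate face, should set C7 (R) and C8 (S); the γ-hydroxy methyl ester then lactonises to the trans-β,γ-disubstituted butyrolactone.

Step 6
Reactants: 10 (4R)-4-benzyl-3-{[(2S,3R)-5-oxo-2-{[(4R)-2,2,4-trimethyl-1,3-dioxolan-4-yl]methyl}oxolan-3-yl]carbonyl}-1,3-oxazolidin-2-one
Product: 12 (2S,3R)-5-oxo-2-{[(4R)-2,2,4-trimethyl-1,3-dioxolan-4-yl]methyl}oxolane-3-carboxylic acid, via peroxy acid 11 (not isolated)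
Conditions: LiOH·H2O (2 equiv), 30% H2O2 (4 equiv), THF–H2O (3:1), 0 °C; aq. Na2SO3; then 1 M HCl to pH 2
Reagents that add atoms: hydrogen peroxide, OO
Why: Lithium hydroperoxide should cleave the exocyclic imide carbonyl selectively (auxiliary hydrolysis), and any lactone opening reverses on acidification because only the γ-lactone to the C8 oxygen can re-form.

Step 7
Reactants: 12 (2S,3R)-5-oxo-2-{[(4R)-2,2,4-trimethyl-1,3-dioxolan-4-yl]methyl}oxolane-3-carboxylic acid
Product: 14 (4R,5S)-4-(2-diazoacetyl)-5-{[(4R)-2,2,4-trimethyl-1,3-dioxolan-4-yl]methyl}oxolan-2-one, via mixed carbonic anhydride 13 (not isolated)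
Conditions: i-BuOCOCl, N-methylmorpholine, THF, −20 °C; then CH2N2 (Et2O, excess), −20 → 0 °C
Reagents that add atoms: diazomethane, C=[N+]=[N-]
Why: Acylation of diazomethane by the mixed anhydride (first stage of an Arndt–Eistert sequence) should attach C5 to the C6 carbonyl under near-neutral conditions that spare the lactone and the C7 centre.

Step 8
Reactants: 14 (4R,5S)-4-(2-diazoacetyl)-5-{[(4R)-2,2,4-trimethyl-1,3-dioxolan-4-yl]methyl}oxolan-2-one
Product: 15 (4R,5S)-4-(2-chloroacetyl)-5-{[(4R)-2,2,4-trimethyl-1,3-dioxolan-4-yl]methyl}oxolan-2-one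
Conditions: HCl (2 M in Et2O, 1.1 equiv), THF, −20 °C, 15 min; NaHCO3 quench
Reagents that add atoms: hydrogen chloride, Cl
Why: Protonation of the diazoketone and displacement of N2 by chloride should give the chloromethyl ketone, and stoichiometric anhydrous acid at low temperature should leave the acetonide intact.

Step 9
Reactants: 15 (4R,5S)-4-(2-chloroacetyl)-5-{[(4R)-2,2,4-trimethyl-1,3-dioxolan-4-yl]methyl}oxolan-2-one
Product: 16 (4S,5S)-4-[(1R)-2-chloro-1-hydroxyethyl]-5-{[(4R)-2,2,4-trimethyl-1,3-dioxolan-4-yl]methyl}oxolan-2-one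
Conditions: (R)-2-methyl-CBS-oxazaborolidine (20 mol%), BH3·SMe2 (0.7 equiv), THF, −20 °C, slow addition of 15; MeOH quench
Reagents that add atoms: none
Why: Corey–Bakshi–Shibata reduction under catalyst control, with CH2Cl as the small and the ring carbon C7 as the large substituent, should deliver the (R)-chlorohydrin, which is the C6 configuration of the target; borane does not reduce the lactone at this temperature.

Step 10
Reactants: 16 (4S,5S)-4-[(1R)-2-chloro-1-hydroxyethyl]-5-{[(4R)-2,2,4-trimethyl-1,3-dioxolan-4-yl]methyl}oxolan-2-one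
Product: 17 (4R,5S)-4-[(1R)-1-(TBS-oxy)-2-chloroethyl]-5-{[(4R)-2,2,4-trimethyl-1,3-dioxolan-4-yl]methyl}oxolan-2-one
Conditions: TBSOTf (1.3 equiv), 2,6-lutidine, CH2Cl2, −78 → 0 °C
Reagents that add atoms: tert-butyldimethylsilyl triflate, CC(C)(C)[Si](C)(C)OS(=O)(=O)C(F)(F)F
Why: Silylation of the secondary alcohol should block the C6 oxygen from lactone migration (C8 to C6) and from closing onto C5 in every later basic step.

Step 11
Reactants: 17 (4R,5S)-4-[(1R)-1-(TBS-oxy)-2-chloroethyl]-5-{[(4R)-2,2,4-trimethyl-1,3-dioxolan-4-yl]methyl}oxolan-2-one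
Product: 18 (4R,5S)-4-[(1R)-1-(TBS-oxy)-2-chloroethyl]-5-[(2R)-2,3-dihydroxy-2-methylpropyl]oxolan-2-one
Conditions: AcOH–H2O–THF (3:1:1), 40 °C
Reagents that add atoms: none
Why: Mild acetal hydrolysis should free the C1/C10 diol while the hindered secondary silyl ether, the primary chloride and the lactone survive aqueous acetic acid.

Step 12
Reactants: 18 (4R,5S)-4-[(1R)-1-(TBS-oxy)-2-chloroethyl]-5-[(2R)-2,3-dihydroxy-2-methylpropyl]oxolan-2-one
Product: 19 (2R)-3-{(2S,3R)-3-[(1R)-1-(TBS-oxy)-2-chloroethyl]-5-oxooxolan-2-yl}-2-hydroxy-2-methylpropanal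
Conditions: TEMPO (10 mol%), PhI(OAc)2 (1.2 equiv), CH2Cl2, rt; used crude
Reagents that add atoms: none
Why: Oxoammonium (TEMPO) oxidation is selective for the primary alcohol, and the tertiary C10 hydroxyl cannot be oxidised or epimerised.

Step 13
Reactants: 20 but-3-yn-2-ol (racemic)
Product: 21 but-3-yn-2-yl methanesulfonate
Conditions: MsCl, Et3N, CH2Cl2, 0 °C
Reagents that add atoms: methanesulfonyl chloride, CS(=O)(=O)Cl
Why: Mesylation activates the propargylic carbinol (the future C4) for substitution.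

Step 14
Reactants: 21 but-3-yn-2-yl methanesulfonate; 22 triphenylmethanethiol
Product: 23 but-3-yn-2-yl trityl sulfide
Conditions: K2CO3, DMF, rt
Reagents that add atoms: none
Why: SN2 displacement of the activated propargylic mesylate by the soft trityl thiolate (thio-Williamson reaction) should install the protected C4 sulfur; the C4 configuration is irrelevant.

Step 15
Reactants: 19 (2R)-3-{(2S,3R)-3-[(1R)-1-(TBS-oxy)-2-chloroethyl]-5-oxooxolan-2-yl}-2-hydroxy-2-methylpropanal; 23 but-3-yn-2-yl trityl sulfide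
Product: 24 (4R,5S)-4-[(1R)-1-(TBS-oxy)-2-chloroethyl]-5-[(2R)-2,3-dihydroxy-2-methyl-6-(tritylsulfanyl)hept-4-yn-1-yl]oxolan-2-one (epimers at carbinol C1 and at C4)
Conditions: 23 (2.5 equiv), n-BuLi (2.4 equiv), THF, −78 °C; then 19, −78 °C; aq. NH4Cl at −78 °C
Reagents that add atoms: none
Why: 1,2-Addition of the lithium acetylide to the aldehyde should form C1–C2 much faster than attack on the γ-lactone at −78 °C, the first equivalent being consumed by the C10 hydroxyl.

Step 16
Reactants: 24 (4R,5S)-4-[(1R)-1-(TBS-oxy)-2-chloroethyl]-5-[(2R)-2,3-dihydroxy-2-methyl-6-(tritylsulfanyl)hept-4-yn-1-yl]oxolan-2-one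
Product: 25 (4R,5S)-4-[(1R)-1-(TBS-oxy)-2-chloroethyl]-5-[(2R)-2-hydroxy-2-methyl-3-oxo-6-(tritylsulfanyl)hept-4-yn-1-yl]oxolan-2-one (C4 epimers)
Conditions: MnO2 (activated, 20 equiv), CH2Cl2, rt
Reagents that add atoms: none
Why: Manganese dioxide oxidises the propargylic alcohol selectively and leaves the thioether and the tertiary alcohol alone.

Step 17
Reactants: 25 (4R,5S)-4-[(1R)-1-(TBS-oxy)-2-chloroethyl]-5-[(2R)-2-hydroxy-2-methyl-3-oxo-6-(tritylsulfanyl)hept-4-yn-1-yl]oxolan-2-one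
Product: 27 (4R,5S)-4-[(1R)-1-(TBS-oxy)-2-chloroethyl]-5-({(2R)-2-methyl-3-oxo-5-[1-(tritylsulfanyl)ethyl]-2,3-dihydrofuran-2-yl}methyl)oxolan-2-one (C4 epimers), via diethylamino enone 26 (not isolated)
Conditions: Et2NH (1.5 equiv), EtOH, rt; then AcOH–H2O–THF, rt
Reagents that add atoms: none
Why: Conjugate addition of the amine to the ynone, then acid-promoted addition–elimination by the C10 hydroxyl (formal 5-endo-dig oxa-Michael cyclisation of an α'-hydroxy ynone), is the established route to 2,2-disubstituted 3(2H)-furanones and forms the O–C3 bond.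

Step 18
Reactants: 27 (4R,5S)-4-[(1R)-1-(TBS-oxy)-2-chloroethyl]-5-({(2R)-2-methyl-3-oxo-5-[1-(tritylsulfanyl)ethyl]-2,3-dihydrofuran-2-yl}methyl)oxolan-2-one
Product: 28 (4R,5S)-4-[(1R)-1-(TBS-oxy)-2-chloroethyl]-5-{[(2R)-2-methyl-3-oxo-5-(1-sulfanylethyl)-2,3-dihydrofuran-2-yl]methyl}oxolan-2-one (C4 epimers)
Conditions: TFA (5% v/v), Et3SiH (3 equiv), CH2Cl2, 0 °C, 20 min; used at once
Reagents that add atoms: none
Why: Acidolytic S-detritylation with silane reduction of the trityl cation should free the thiol under brief anhydrous conditions that the silyl ether tolerates.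

Step 19
Reactants: 28 (4R,5S)-4-[(1R)-1-(TBS-oxy)-2-chloroethyl]-5-{[(2R)-2-methyl-3-oxo-5-(1-sulfanylethyl)-2,3-dihydrofuran-2-yl]methyl}oxolan-2-one
Product: 29 eleven-membered sulfide (S between C4 and C5; 6-O-TBS 3,10-epoxy-1-oxo-13-norgermacr-2-en-8,12-olide frame; 6R,7R,8S,10R; C4 epimers)
Conditions: Cs2CO3 (3 equiv), degassed DMF, 50 °C, syringe-pump addition of 28 (final 1 mM)
Reagents that add atoms: none
Why: Intramolecular S-alkylation of the caesium thiolate at the primary C5 chloride under high dilution (exo-tet closure, ten-membered when counted through the furanone oxygen) should form the S–C5 bond; both C4 epimers may cyclise since they converge later.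

Step 20
Reactants: 29 eleven-membered sulfide
Product: 31 eleven-membered sulfone (C4–SO2–C5; 6-O-TBS; 6R,7R,8S,10R; C4 epimers), via sulfoxide 30 (not isolated)
Conditions: (NH4)6Mo7O24·4H2O (10 mol%), 30% H2O2 (4 equiv), EtOH, 0 °C → rt
Reagents that add atoms: hydrogen peroxide, OO
Why: Molybdate-catalysed peroxide oxidation takes the sulfide through the sulfoxide to the sulfone chemoselectively, the electron-poor furanone alkene being inert to this oxidant.

Step 21
Reactants: 31 eleven-membered sulfone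
Product: 34 (4Z,6S,7R,8S,10R)-6-(TBS-oxy)-3,10-epoxy-1-oxo-13-norgermacra-2,4-dien-8,12-olide, via C4-chloro sulfone 32 (not isolated), via episulfone 33 (not isolated)
Conditions: t-BuOK (1.05 equiv), THF, −78 °C; NCS (1.05 equiv), −78 → −40 °C; then t-BuOK (3 equiv), −78 → 0 °C; aq. NH4Cl
Reagents that add atoms: none
Why: Deprotonation at C4, the most acidic C–H (α to the sulfone and the γ-position of the furanone, whose dienolates react with electrophiles at this exocyclic carbon), and chlorination by NCS should give the tertiary α-chloro sulfone 32; further tert-butoxide then removes a C5 proton and the carbanion displaces chloride in a 3-exo-tet closure to the cis-fused episulfone 33, which loses SO2 cheletropically, forming the C4=C5 bond and contracting the eleven-membered thiacycle to the ten-membered carbocycle. The closest known reaction type is the Ramberg–Bäcklund reaction with in situ halogenation, an established ring contraction of cyclic sulfones to strained cycloalkenes, run here with NCS and tert-butoxide instead of hydroxide to spare the lactone. No stereocentre is created, and the geometry should be Z because the nine-membered ring running through the furanone oxygen (O, C3 to C10) can hold only the cis episulfone and the cis alkene. The step needs site-selective halogenation, secured by the acidity gap between C4–H and C5–H2; it needs 1,3-elimination in preference to E1cB loss of the C6 oxygen, secured by the poorly leaving silyloxy group; and it needs an intact lactone, secured by a non-nucleophilic base at low temperature. Both C4 epimers of 31 converge on the same alkene.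

Step 22
Reactants: 34 (4Z,6S,7R,8S,10R)-6-(TBS-oxy)-3,10-epoxy-1-oxo-13-norgermacra-2,4-dien-8,12-olide
Product: 35 11-(dimethylaminomethyl) derivative of 34 (C11 epimers)
Conditions: LDA (1.2 equiv), THF, −78 °C; CH2=NMe2+ I− (2 equiv), −78 → 0 °C
Reagents that add atoms: Eschenmoser's salt (N,N-dimethylmethyleneiminium iodide), C=[N+](C)C.[I-]
Why: Kinetic enolisation of the lactone α-CH2 (the furanone has no α'-hydrogen because C10 is quaternary) and Mannich reaction with the preformed iminium salt should attach C13.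

Step 23
Reactants: 35 11-(dimethylaminomethyl) derivative of 34
Product: 37 (4Z,6S,7R,8S,10R)-6-(TBS-oxy)-3,10-epoxy-1-oxogermacra-2,4,11(13)-trien-8,12-olide, via trimethylammonium iodide 36 (not isolated)
Conditions: MeI (10 equiv), MeOH, rt; then aq. NaHCO3, CH2Cl2, rt
Reagents that add atoms: none
Why: N-Methylation and mild-base E1cB (Hofmann-type) loss of trimethylamine is the standard unveiling of an α-methylene lactone from its Mannich base.

Step 24
Reactants: 37 (4Z,6S,7R,8S,10R)-6-(TBS-oxy)-3,10-epoxy-1-oxogermacra-2,4,11(13)-trien-8,12-olide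
Product: 38 (4Z,6S,7S,8S,10R)-6-hydroxy-3,10-epoxy-1-oxogermacra-2,4,11(13)-trien-8,12-olide
Conditions: HF·pyridine, pyridine–THF, 0 °C → rt
Reagents that add atoms: none
Why: Buffered acidic fluoride desilylation should free the C6 alcohol without a basic nucleophile that could add to the methylene lactone or trigger lactone migration.

Step 25
Reactants: 38 (4Z,6S,7S,8S,10R)-6-hydroxy-3,10-epoxy-1-oxogermacra-2,4,11(13)-trien-8,12-olide; 39 angelic acid
Product: 41 CNP0293168.1, via angelic 2,4,6-trichlorobenzoic anhydride 40 (not isolated)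
Conditions: 39, 2,4,6-Cl3C6H2COCl, Et3N, toluene, rt, 2 h; then 38, 75 °C
Reagents that add atoms: none
Why: Yamaguchi-type mixed-anhydride esterification without a nucleophilic catalyst transfers the angeloyl group to hindered secondary alcohols without Z-to-E isomerisation to the tiglate, and the alcohol attacks the less hindered angeloyl carbonyl.

**Compound list**
1 | (S)-2-methylglycidol | C[C@]1(CO)CO1 | starting material
2 | (2R)-2-methylpent-4-ene-1,2-diol | C=CC[C@@](CO)(C)O | intermediate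
3 | (4R)-2,2,4-trimethyl-4-(prop-2-en-1-yl)-1,3-dioxolane | C=CC[C@@]1(C)OC(C)(C)OC1 | intermediate
4 | 3-{[(4R)-2,2,4-trimethyl-1,3-dioxolan-4-yl]methyl}-1,2,4-trioxolane (secondary ozonide, not isolated) | C1OOC(C[C@@]2(C)OC(C)(C)OC2)O1 | intermediate
5 | [(4R)-2,2,4-trimethyl-1,3-dioxolan-4-yl]acetaldehyde | O=CC[C@@]1(C)OC(C)(C)OC1 | intermediate
6 | (R)-4-benzyl-1,3-oxazolidin-2-one | O=C1N[C@H](Cc2ccccc2)CO1 | starting material
7 | methyl 4-chloro-4-oxobutanoate | COC(=O)CCC(Cl)=O | starting material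
8 | methyl 4-[(4R)-4-benzyl-2-oxo-1,3-oxazolidin-3-yl]-4-oxobutanoate | COC(=O)CCC(=O)N1[C@H](Cc2ccccc2)COC1=O | intermediate
9 | methyl (3R,4S)-3-{[(4R)-4-benzyl-2-oxo-1,3-oxazolidin-3-yl]carbonyl}-4-hydroxy-5-[(4R)-2,2,4-trimethyl-1,3-dioxolan-4-yl]pentanoate (syn-aldol adduct, not isolated) | COC(=O)C[C@@H](C(=O)N1[C@H](Cc2ccccc2)COC1=O)[C@@H](O)C[C@@]1(C)OC(C)(C)OC1 | intermediate
10 | (4R)-4-benzyl-3-{[(2S,3R)-5-oxo-2-{[(4R)-2,2,4-trimethyl-1,3-dioxolan-4-yl]methyl}oxolan-3-yl]carbonyl}-1,3-oxazolidin-2-one | O=C1C[C@@H](C(=O)N2[C@H](Cc3ccccc3)COC2=O)[C@H](C[C@@]2(C)OC(C)(C)OC2)O1 | intermediate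
11 | (2S,3R)-5-oxo-2-{[(4R)-2,2,4-trimethyl-1,3-dioxolan-4-yl]methyl}oxolane-3-carboperoxoic acid (not isolated) | O=C1C[C@@H](C(=O)OO)[C@H](C[C@@]2(C)OC(C)(C)OC2)O1 | intermediate
12 | (2S,3R)-5-oxo-2-{[(4R)-2,2,4-trimethyl-1,3-dioxolan-4-yl]methyl}oxolane-3-carboxylic acid | O=C1C[C@@H](C(=O)O)[C@H](C[C@@]2(C)OC(C)(C)OC2)O1 | intermediate
13 | mixed isobutyl carbonic anhydride of 12 (not isolated) | O=C1C[C@@H](C(=O)OC(=O)OCC(C)C)[C@H](C[C@@]2(C)OC(C)(C)OC2)O1 | intermediate
14 | (4R,5S)-4-(2-diazoacetyl)-5-{[(4R)-2,2,4-trimethyl-1,3-dioxolan-4-yl]methyl}oxolan-2-one | O=C1C[C@@H](C(=O)C=[N+]=[N-])[C@H](C[C@@]2(C)OC(C)(C)OC2)O1 | intermediate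
15 | (4R,5S)-4-(2-chloroacetyl)-5-{[(4R)-2,2,4-trimethyl-1,3-dioxolan-4-yl]methyl}oxolan-2-one | O=C1C[C@@H](C(=O)CCl)[C@H](C[C@@]2(C)OC(C)(C)OC2)O1 | intermediate
16 | (4S,5S)-4-[(1R)-2-chloro-1-hydroxyethyl]-5-{[(4R)-2,2,4-trimethyl-1,3-dioxolan-4-yl]methyl}oxolan-2-one | O=C1C[C@@H]([C@@H](O)CCl)[C@H](C[C@@]2(C)OC(C)(C)OC2)O1 | intermediate
17 | (4R,5S)-4-[(1R)-1-(TBS-oxy)-2-chloroethyl]-5-{[(4R)-2,2,4-trimethyl-1,3-dioxolan-4-yl]methyl}oxolan-2-one | O=C1C[C@@H]([C@@H](O[Si](C)(C)C(C)(C)C)CCl)[C@H](C[C@@]2(C)OC(C)(C)OC2)O1 | intermediate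
18 | (4R,5S)-4-[(1R)-1-(TBS-oxy)-2-chloroethyl]-5-[(2R)-2,3-dihydroxy-2-methylpropyl]oxolan-2-one | O=C1C[C@@H]([C@@H](O[Si](C)(C)C(C)(C)C)CCl)[C@H](C[C@@](C)(O)CO)O1 | intermediate
19 | (2R)-3-{(2S,3R)-3-[(1R)-1-(TBS-oxy)-2-chloroethyl]-5-oxooxolan-2-yl}-2-hydroxy-2-methylpropanal | O=C1C[C@@H]([C@@H](O[Si](C)(C)C(C)(C)C)CCl)[C@H](C[C@@](C)(O)C=O)O1 | intermediate
20 | but-3-yn-2-ol (racemic) | CC(O)C#C | starting material
21 | but-3-yn-2-yl methanesulfonate | CC(OS(C)(=O)=O)C#C | intermediate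
22 | triphenylmethanethiol | SC(c1ccccc1)(c1ccccc1)c1ccccc1 | starting material
23 | but-3-yn-2-yl trityl sulfide | CC(SC(c1ccccc1)(c1ccccc1)c1ccccc1)C#C | intermediate
24 | (4R,5S)-4-[(1R)-1-(TBS-oxy)-2-chloroethyl]-5-[(2R)-2,3-dihydroxy-2-methyl-6-(tritylsulfanyl)hept-4-yn-1-yl]oxolan-2-one (C1 and C4 epimers) | O=C1C[C@@H]([C@@H](O[Si](C)(C)C(C)(C)C)CCl)[C@H](C[C@@](C)(O)C(O)C#CC(C)SC(c2ccccc2)(c2ccccc2)c2ccccc2)O1 | intermediate
25 | (4R,5S)-4-[(1R)-1-(TBS-oxy)-2-chloroethyl]-5-[(2R)-2-hydroxy-2-methyl-3-oxo-6-(tritylsulfanyl)hept-4-yn-1-yl]oxolan-2-one (C4 epimers) | O=C1C[C@@H]([C@@H](O[Si](C)(C)C(C)(C)C)CCl)[C@H](C[C@@](C)(O)C(=O)C#CC(C)SC(c2ccccc2)(c2ccccc2)c2ccccc2)O1 | intermediate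
26 | (4R,5S)-4-[(1R)-1-(TBS-oxy)-2-chloroethyl]-5-[(2R)-5-(diethylamino)-2-hydroxy-2-methyl-3-oxo-6-(tritylsulfanyl)hept-4-en-1-yl]oxolan-2-one (enaminone, not isolated) | O=C1C[C@@H]([C@@H](O[Si](C)(C)C(C)(C)C)CCl)[C@H](C[C@@](C)(O)C(=O)C=C(N(CC)CC)C(C)SC(c2ccccc2)(c2ccccc2)c2ccccc2)O1 | intermediate
27 | (4R,5S)-4-[(1R)-1-(TBS-oxy)-2-chloroethyl]-5-({(2R)-2-methyl-3-oxo-5-[1-(tritylsulfanyl)ethyl]-2,3-dihydrofuran-2-yl}methyl)oxolan-2-one (C4 epimers) | O=C1C[C@@H]([C@@H](O[Si](C)(C)C(C)(C)C)CCl)[C@H](C[C@@]2(C)OC(=CC2=O)C(C)SC(c3ccccc3)(c3ccccc3)c3ccccc3)O1 | intermediate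
28 | (4R,5S)-4-[(1R)-1-(TBS-oxy)-2-chloroethyl]-5-{[(2R)-2-methyl-3-oxo-5-(1-sulfanylethyl)-2,3-dihydrofuran-2-yl]methyl}oxolan-2-one (C4 epimers) | O=C1C[C@@H]([C@@H](O[Si](C)(C)C(C)(C)C)CCl)[C@H](C[C@@]2(C)OC(=CC2=O)C(C)S)O1 | intermediate
29 | eleven-membered sulfide, S between C4 and C5, 6-O-TBS, saturated lactone (6R,7R,8S,10R; C4 epimers) | C1C(=O)O[C@H]2C[C@@]3(C)OC(=CC3=O)C(C)SC[C@H](O[Si](C)(C)C(C)(C)C)[C@H]12 | intermediate
30 | sulfoxide of 29 (not isolated) | C1C(=O)O[C@H]2C[C@@]3(C)OC(=CC3=O)C(C)S(=O)C[C@H](O[Si](C)(C)C(C)(C)C)[C@H]12 | intermediate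
31 | eleven-membered C4–SO2–C5 sulfone, 6-O-TBS, saturated lactone (6R,7R,8S,10R; C4 epimers) | C1C(=O)O[C@H]2C[C@@]3(C)OC(=CC3=O)C(C)S(=O)(=O)C[C@H](O[Si](C)(C)C(C)(C)C)[C@H]12 | intermediate
32 | C4-chloro derivative of sulfone 31 (not isolated) | C1C(=O)O[C@H]2C[C@@]3(C)OC(=CC3=O)C(C)(Cl)S(=O)(=O)C[C@H](O[Si](C)(C)C(C)(C)C)[C@H]12 | intermediate
33 | C4–C5 episulfone (thiirane 1,1-dioxide fused cis to the ten-membered ring, not isolated) | C1C(=O)O[C@H]2C[C@@]3(C)OC(=CC3=O)C4(C)C(S4(=O)=O)[C@H](O[Si](C)(C)C(C)(C)C)[C@H]12 | intermediate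
34 | (4Z,6S,7R,8S,10R)-6-(TBS-oxy)-3,10-epoxy-1-oxo-13-norgermacra-2,4-dien-8,12-olide | C1C(=O)O[C@H]2C[C@@]3(C)OC(=CC3=O)/C(C)=C\[C@H](O[Si](C)(C)C(C)(C)C)[C@H]12 | intermediate
35 | 11-(dimethylaminomethyl) derivative of 34 (C11 epimers) | CN(C)CC1C(=O)O[C@H]2C[C@@]3(C)OC(=CC3=O)/C(C)=C\[C@H](O[Si](C)(C)C(C)(C)C)[C@H]12 | intermediate
36 | N-methyl quaternary ammonium iodide of 35 (not isolated) | C[N+](C)(C)CC1C(=O)O[C@H]2C[C@@]3(C)OC(=CC3=O)/C(C)=C\[C@H](O[Si](C)(C)C(C)(C)C)[C@H]12.[I-] | intermediate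
37 | (4Z,6S,7R,8S,10R)-6-(TBS-oxy)-3,10-epoxy-1-oxogermacra-2,4,11(13)-trien-8,12-olide | C=C1C(=O)O[C@H]2C[C@@]3(C)OC(=CC3=O)/C(C)=C\[C@H](O[Si](C)(C)C(C)(C)C)[C@H]12 | intermediate
38 | (4Z,6S,7S,8S,10R)-6-hydroxy-3,10-epoxy-1-oxogermacra-2,4,11(13)-trien-8,12-olide | C=C1C(=O)O[C@H]2C[C@@]3(C)OC(=CC3=O)/C(C)=C\[C@H](O)[C@H]12 | intermediate
39 | angelic acid, (Z)-2-methylbut-2-enoic acid | C/C=C(/C)C(=O)O | starting material
40 | angelic 2,4,6-trichlorobenzoic anhydride (not isolated) | C/C=C(/C)C(=O)OC(=O)c1c(Cl)cc(Cl)cc1Cl | intermediate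
41 | CNP0293168.1, (4Z,6S,7R,8S,10R)-6-angeloyloxy-3,10-epoxy-1-oxogermacra-2,4,11(13)-trien-8,12-olide | C=C1C(=O)O[C@H]2C[C@@]3(C)OC(=CC3=O)/C(C)=C\[C@H](OC(=O)/C(C)=C\C)[C@H]12 | target

**Count**
Total steps: 25. Longest linear sequence: 22 steps (1–3, 5–12, 15–25).

**Steps most likely to fail**

1. Step 19 (macrocyclic S-alkylation). Intramolecular displacement at the β-silyloxy primary chloride may be slow enough that intermolecular oligomerisation or oxidative disulfide formation wins. The fallback sets out from 27 and returns at 29. Compound 27 would be desilylated with HF·pyridine to the chlorohydrin trityl sulfide F1 and detritylated (TFA, Et3SiH) to the chlorohydrin thiol F2. Under Cs2CO3 in DMF at high dilution, F2 should close to the terminal C5–C6 epoxy thiol F3, and the thiolate then opens the epoxide at the unhindered C5 terminus (intramolecular epoxide thiolysis) to the C6-hydroxy thiacycle F4. Silylation of F4 (TBSOTf, 2,6-lutidine) gives 29. The exposed C6 alkoxide makes lactone migration the thing to watch in this variant.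

2. Step 21 (one-flask halogenation and ring contraction). Chlorination may occur more than once or away from C4, the C5 carbanion may expel the C6 silyloxy group instead of closing the three-membered ring, or the alkoxide may degrade the dienone product. The fallback sets out from 31 and returns at 34, and separates the two events as a classical two-stage Ramberg–Bäcklund reaction. Sulfone 31 would be brominated at C4 under mild base (DBU, NBS, CH2Cl2, 0 °C) and the C4-bromo sulfone F5 isolated and purified. F5 would then be treated with KHMDS in THF at −78 °C, with no halogen source or alkoxide present and with the better leaving group, passing through episulfone 33 to 34.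

3. Step 22 (enolate aminomethylation next to the dienone). The amide base may deprotonate C6–H of the cross-conjugated furanone dienone, or add to it, instead of enolising the lactone. The fallback sets out from 31 and returns at 35, moving the Mannich step in front of the ring contraction, where no dienone exists. Sulfone 31 would be treated with LiHMDS (2.2 equiv; the unreactive C4 anion forms first, then the lactone enolate) and Eschenmoser's salt to give the Mannich-base sulfone F6. F6 would then be submitted to the conditions of step 21 and should pass through the C4-chloro amino sulfone F7 and the amino episulfone F8 to 35.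

Further compounds
F1 | step 19 | (4S,5S)-4-[(1R)-2-chloro-1-hydroxyethyl]-5-({(2R)-2-methyl-3-oxo-5-[1-(tritylsulfanyl)ethyl]-2,3-dihydrofuran-2-yl}methyl)oxolan-2-one | O=C1C[C@@H]([C@@H](O)CCl)[C@H](C[C@@]2(C)OC(=CC2=O)C(C)SC(c3ccccc3)(c3ccccc3)c3ccccc3)O1
F2 | step 19 | (4S,5S)-4-[(1R)-2-chloro-1-hydroxyethyl]-5-{[(2R)-2-methyl-3-oxo-5-(1-sulfanylethyl)-2,3-dihydrofuran-2-yl]methyl}oxolan-2-one | O=C1C[C@@H]([C@@H](O)CCl)[C@H](C[C@@]2(C)OC(=CC2=O)C(C)S)O1
F3 | step 19 | C5–C6 epoxy thiol (terminal oxirane on C7 of the lactone, not isolated) | O=C1C[C@@H]([C@@H]2CO2)[C@H](C[C@@]2(C)OC(=CC2=O)C(C)S)O1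
F4 | step 19 | eleven-membered sulfide with free C6 hydroxyl (S between C4 and C5) | C1C(=O)O[C@H]2C[C@@]3(C)OC(=CC3=O)C(C)SC[C@H](O)[C@H]12
F5 | step 21 | C4-bromo derivative of sulfone 31 | C1C(=O)O[C@H]2C[C@@]3(C)OC(=CC3=O)C(C)(Br)S(=O)(=O)C[C@H](O[Si](C)(C)C(C)(C)C)[C@H]12
F6 | step 22 | 11-(dimethylaminomethyl) derivative of sulfone 31 | CN(C)CC1C(=O)O[C@H]2C[C@@]3(C)OC(=CC3=O)C(C)S(=O)(=O)C[C@H](O[Si](C)(C)C(C)(C)C)[C@H]12
F7 | step 22 | C4-chloro derivative of F6 (not isolated) | CN(C)CC1C(=O)O[C@H]2C[C@@]3(C)OC(=CC3=O)C(C)(Cl)S(=O)(=O)C[C@H](O[Si](C)(C)C(C)(C)C)[C@H]12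
F8 | step 22 | C4–C5 episulfone of the Mannich base (not isolated) | CN(C)CC1C(=O)O[C@H]2C[C@@]3(C)OC(=CC3=O)C4(C)C(S4(=O)=O)[C@H](O[Si](C)(C)C(C)(C)C)[C@H]12
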